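**Strategy.** Numbering atoms by their position in the target SMILES, the C19–C20 bond is the only bond common to the cyclopentane and the cycloheptene, so its removal exposes the ten-membered perimeter C23–C22–C21–C20–C26–C13–C14–C16–C18–C19. A (Z)-cyclodec-6-ene-1,4-dione bearing the C16 silyl ether and a protected C12–C11 arm is therefore closed by a transannular aldol condensation that creates C19–C20, and with it both carbocycles, as a ring-fused cyclopentenone. The enone is then relayed to the cis-fused carbinol, and its arm is joined by B-alkyl Suzuki coupling to a trans-fused oxepane–cyclohexane enol triflate assembled by a bis-epoxide cascade.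

Key step: step 18

Remark: C-labels (C5 … C36) are atom positions in the target SMILES; compound names use their own locants.
Remark: the carbinol carbons C20 and C23 are carried as stereo-mixtures (racemic before step 12) up to compound 26, because both become ketone carbons in 27; their SMILES are left undefined at these centres.
Remark: the key-step precursor and product are written with full descriptors, (6Z,8R) and (7R), which follow from C16 (R) of the target.

Step 1
Reactants: 1 methyl isobutyrate; 2 acrolein; 3 propanoyl chloride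
Product: 5 methyl 2,2-dimethyl-3-(propanoyloxy)pent-4-enoate (racemic), via lithium aldolate 4 (not isolated)
Conditions: LiN(iPr)2, THF, −78 °C; 2; then 3, −78 → 0 °C
Reagents that add atoms: none
Why: Kinetic aldol addition of the ester lithium enolate to the carbonyl of acrolein (1,2-addition at low temperature) followed by O-acylation of the aldolate should give the β-acyloxy ester, the new C20 centre being left racemic because it is later oxidised.

Step 2
Reactants: 5 methyl 2,2-dimethyl-3-(propanoyloxy)pent-4-enoate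
Product: 6 6-ethenyl-3,5,5-trimethyloxane-2,4-dione
Conditions: LiN(SiMe3)2 (2.2 equiv), THF, −78 → 0 °C; aq. HCl
Reagents that add atoms: none
Why: Intramolecular Claisen condensation (Dieckmann-type lactone closure) of the propanoate enolate onto the non-enolisable neopentyl methyl ester should close the six-membered β-keto lactone and is driven by deprotonation of the product, the low temperature keeping the sigmatropic ester-enolate Claisen rearrangement of the allylic ester at bay.

Step 3
Reactants: 6 6-ethenyl-3,5,5-trimethyloxane-2,4-dione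
Product: 7 6-ethenyl-3,5,5-trimethyl-2-oxo-5,6-dihydro-2H-pyran-4-yl trifluoromethanesulfonate
Conditions: Tf2O, Et3N, CH2Cl2, −78 °C
Reagents that add atoms: trifluoromethanesulfonic anhydride, O=S(=O)(OS(=O)(=O)C(F)(F)F)C(F)(F)F
Why: The β-keto lactone can enolise only toward C14 because C26 is quaternary, so O-sulfonylation should give a single vinylogous acyl triflate in which the ring forces the C16 carbonyl and C26 to be cis across C13=C14.

Step 4
Reactants: 8 4-methoxybenzyl alcohol; 9 ethyl vinyl ether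
Product: 10 4-methoxybenzyl vinyl ether
Conditions: Pd(OAc)2 (2 mol %), 1,10-phenanthroline (2 mol %), neat 9 (excess), rt
Reagents that add atoms: none
Why: Palladium diacetate–phenanthroline catalysed transfer vinylation (transetherification) of a primary alcohol in excess vinyl ether is an established route to benzylic vinyl ethers.

Step 5
Reactants: 10 4-methoxybenzyl vinyl ether; 7 enol triflate
Product: 12 6-ethenyl-4-[2-(4-methoxybenzyloxy)ethyl]-3,5,5-trimethyl-5,6-dihydro-2H-pyran-2-one, via alkylborane 11 (not isolated)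
Conditions: 9-BBN, THF, 0 °C → rt; then 7, Pd(dppf)Cl2 (5 mol %), AsPh3, K3PO4 (aq), DMF, rt
Reagents that add atoms: none
Why: Hydroboration of the enol ether places boron on the terminal carbon, and B-alkyl Suzuki–Miyaura coupling of this primary alkylborane with the electron-poor vinyl triflate should install the C12–C11 arm at C13 with retention of the ring-locked alkene geometry.

Step 6
Reactants: 12 lactone
Product: 13 (2Z)-5-hydroxy-N-methoxy-3-[2-(4-methoxybenzyloxy)ethyl]-N,2,4,4-tetramethylhepta-2,6-dienamide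
Conditions: MeNH(OMe)·HCl, iPrMgCl, THF, −20 → 0 °C
Reagents that add atoms: N,O-dimethylhydroxylamine hydrochloride, CNOC.Cl
Why: Weinreb aminolysis of the lactone with the magnesium amide should open the ring to the hydroxy amide while the tetrasubstituted alkene keeps the Z geometry inherited from the lactone.

Step 7
Reactants: 13 hydroxy Weinreb amide
Product: 14 (2Z)-N-methoxy-3-[2-(4-methoxybenzyloxy)ethyl]-N,2,4,4-tetramethyl-5-(triethylsilyloxy)hepta-2,6-dienamide
Conditions: Et3SiOTf, 2,6-lutidine, CH2Cl2, −78 °C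
Reagents that add atoms: triethylsilyl trifluoromethanesulfonate, CC[Si](CC)(CC)OS(=O)(=O)C(F)(F)F
Why: Silylation of the neopentyl allylic alcohol with the silyl triflate blocks relactonisation and protects the C20 hydroxyl for the organolithium step.

Step 8
Reactants: 15 penta-1,4-dien-3-ol
Product: 16 3-(triethylsilyloxy)penta-1,4-diene
Conditions: Et3SiCl, imidazole, CH2Cl2, 0 °C → rt
Reagents that add atoms: chlorotriethylsilane, CC[Si](CC)(CC)Cl
Why: Standard silyl ether formation protects the carbinol that will become C23.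

Step 9
Reactants: 16 3-(triethylsilyloxy)penta-1,4-diene
Product: 18 3-(triethylsilyloxy)pent-4-en-1-ol (racemic), via alkylborane 17 (not isolated)
Conditions: 9-BBN (1.0 equiv), THF, 0 °C → rt; then NaOH, H2O2, 0 °C
Reagents that add atoms: hydrogen peroxide, OO
Why: Anti-Markovnikov hydroboration–oxidation with one equivalent of the bulky borane should functionalise only one of the two equivalent vinyl groups in a statistical mono-addition, giving the racemic primary alcohol.

Step 10
Reactants: 18 3-(triethylsilyloxy)pent-4-en-1-ol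
Product: 19 5-iodo-3-(triethylsilyloxy)pent-1-ene
Conditions: I2, PPh3, imidazole, CH2Cl2, 0 °C
Reagents that add atoms: iodine, II
Why: Appel-type iodination converts the primary alcohol into the iodide without touching the allylic silyl ether.

Step 11
Reactants: 19 5-iodo-3-(triethylsilyloxy)pent-1-ene; 14 silylated Weinreb amide
Product: 21 (7Z)-8-[2-(4-methoxybenzyloxy)ethyl]-7,9,9-trimethyl-3,10-bis(triethylsilyloxy)dodeca-1,7,11-trien-6-one, via organolithium 20 (not isolated)
Conditions: t-BuLi (2.1 equiv), Et2O, −78 °C; then 14, THF, −78 → 0 °C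
Reagents that add atoms: none
Why: Iodine–lithium exchange followed by acyl substitution at the Weinreb amide, whose chelated tetrahedral adduct prevents over-addition, should give the α,β-unsaturated ketone with the C18–C19–C23 chain in place.

Step 12
Reactants: 21 trienone
Product: 22 (6R,7Z)-8-[2-(4-methoxybenzyloxy)ethyl]-7,9,9-trimethyl-3,10-bis(triethylsilyloxy)dodeca-1,7,11-trien-6-ol
Conditions: (S)-2-methyl-CBS-oxazaborolidine (20 mol %), catecholborane, toluene, −78 °C
Reagents that add atoms: none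
Why: Corey–Bakshi–Shibata reduction, in which the α-branched alkenyl group acts as the large substituent, should set C16 as R under catalyst control regardless of the remote racemic centres, and catecholborane at low temperature spares the vinyl groups.

Step 13
Reactants: 22 allylic alcohol
Product: 23 (6R,7Z)-6-(tert-butyldimethylsilyloxy)-8-[2-(4-methoxybenzyloxy)ethyl]-7,9,9-trimethyl-3,10-bis(triethylsilyloxy)dodeca-1,7,11-triene
Conditions: t-BuMe2SiOTf, 2,6-lutidine, CH2Cl2, −78 → 0 °C
Reagents that add atoms: tert-butyldimethylsilyl trifluoromethanesulfonate, CC(C)(C)[Si](C)(C)OS(=O)(=O)C(F)(F)F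
Why: Silylation with the silyl triflate protects the hindered allylic C16 alcohol as the ether required in the key-step precursor.

Step 14
Reactants: 23 tris-silyl ether
Product: 24 (6R,7Z)-6-(tert-butyldimethylsilyloxy)-8-[2-(4-methoxybenzyloxy)ethyl]-7,9,9-trimethyldodeca-1,7,11-triene-3,10-diol
Conditions: PPTS, MeOH/CH2Cl2, 0 °C → rt
Reagents that add atoms: none
Why: Mild acid methanolysis should cleave the two secondary triethylsilyl ethers much faster than the bulkier tert-butyldimethylsilyl ether, freeing both vinyl carbinols.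

Step 15
Reactants: 24 triene diol
Product: 25 (6Z,8R)-8-(tert-butyldimethylsilyloxy)-6-[2-(4-methoxybenzyloxy)ethyl]-5,5,7-trimethylcyclodeca-2,6-diene-1,4-diol
Conditions: second-generation Grubbs catalyst (10 mol %), CH2Cl2 (1 mM), 40 °C
Reagents that add atoms: none
Why: Ring-closing metathesis of the two terminal vinyl groups forms C21=C22 and the ten-membered ring, the cis tetrasubstituted alkene and the gem-dimethyl group pre-organising the chain and high dilution suppressing oligomerisation.

Step 16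
Reactants: 25 cyclodecadiene diol
Product: 26 (6Z,8R)-8-(tert-butyldimethylsilyloxy)-6-[2-(4-methoxybenzyloxy)ethyl]-5,5,7-trimethylcyclodec-6-ene-1,4-diol
Conditions: H2 (1 atm), RhCl(PPh3)3 (10 mol %), benzene, rt
Reagents that add atoms: none
Why: Homogeneous hydrogenation with RhCl(PPh3)3 reduces the disubstituted ring alkene and leaves the hindered tetrasubstituted alkene, the benzylic ether and the allylic C–O bond untouched.

Step 17
Reactants: 26 cyclodecene diol
Product: 27 (6Z,8R)-8-(tert-butyldimethylsilyloxy)-6-[2-(4-methoxybenzyloxy)ethyl]-5,5,7-trimethylcyclodec-6-ene-1,4-dione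
Conditions: Dess–Martin periodinane, pyridine, CH2Cl2, 0 °C → rt
Reagents that add atoms: none
Why: Dess–Martin oxidation of both secondary alcohols under buffered conditions should deliver the 1,4-diketone and remove the two stereo-mixture centres.

Step 18
Reactants: 27 cyclodecenedione
Product: 29 (7R)-7-(tert-butyldimethylsilyloxy)-5-[2-(4-methoxybenzyloxy)ethyl]-4,4,6-trimethyl-2,3,7,8-tetrahydroazulen-1(4H)-one, via ketol 28 (not isolated)
Conditions: KOt-Bu (0.3 equiv), t-BuOH/THF, 0 → 40 °C
Reagents that add atoms: none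
Why: Catalytic alkoxide reversibly enolises the C23 ketone toward C19, the enolate adds across the ring to the C20 carbonyl to give ketol 28, and E1cB loss of water drives the sequence to the tetrasubstituted enone; the closest known reaction is the transannular aldol condensation of cyclodecane-1,4-diones to bicyclo[5.3.0]decenones, the ring version of the 1,4-diketone to cyclopentenone cyclisation. The cyclopentane closes in the 5-(enolendo)-exo-trig mode, the less favourable enolate mode that is nevertheless the normal course for 1,4-diketones, and the cycloheptene closes at the same time in the 7-(enolexo)-exo-trig mode. No new stereocentre remains because C19 and C20 end as alkene carbons, and C16 is not touched. The step needs regioselective bond formation, which the substrate secures because C26 is quaternary and every other enolate–carbonyl pairing (C21 on C23 or C22 on C20) would give a cyclopropanol. It also needs C19 and C20 to approach each other, which the Z alkene C13=C14 and the gem-dimethyl group enforce across the ring, while the C16 silyl ether sits γ to the C23 carbonyl and cannot be eliminated.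

Step 19
Reactants: 29 bicyclic enone
Product: 30 (1R,7R)-7-(tert-butyldimethylsilyloxy)-5-[2-(4-methoxybenzyloxy)ethyl]-4,4,6-trimethyl-1,2,3,4,7,8-hexahydroazulen-1-ol
Conditions: (S)-2-methyl-CBS-oxazaborolidine (20 mol %), catecholborane, toluene, −78 → −40 °C
Reagents that add atoms: none
Why: Corey–Bakshi–Shibata reduction of the 2,3-disubstituted cyclopentenone, with the α-substituted alkene carbon as the large group, should give the 1R allylic alcohol under catalyst control and so provide the handle that dictates the face of the next step.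

Step 20
Reactants: 30 allylic alcohol
Product: 31 (1R,3aR,7R,8aR)-7-(tert-butyldimethylsilyloxy)-5-[2-(4-methoxybenzyloxy)ethyl]-4,4,6-trimethyl-1,2,3,3a,4,7,8,8a-octahydroazulen-1-ol
Conditions: H2 (1 atm), [Ir(cod)(PCy3)(py)]PF6 (10 mol %), CH2Cl2, rt
Reagents that add atoms: none
Why: Hydroxyl-directed hydrogenation with the cationic iridium catalyst delivers both hydrogens to the face of the C23 hydroxyl, so the tetrasubstituted C19=C20 bond becomes the cis ring fusion with C19 and C20 both R, while the undirected and shielded C13=C14 alkene is left.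

Step 21
Reactants: 31 cis-fused alcohol
Product: 32 (3aR,7R,8aR)-7-(tert-butyldimethylsilyloxy)-5-[2-(4-methoxybenzyloxy)ethyl]-4,4,6-trimethyl-3,3a,4,7,8,8a-hexahydroazulen-1(2H)-one
Conditions: Dess–Martin periodinane, pyridine, CH2Cl2, 0 °C
Reagents that add atoms: none
Why: Dess–Martin oxidation under pyridine buffering returns the C23 ketone without epimerising the adjacent C19 centre.

Step 22
Reactants: 32 cis-fused ketone
Product: 33 (3aR,7R,8aR)-7-(tert-butyldimethylsilyloxy)-5-[2-(4-methoxybenzyloxy)ethyl]-4,4,6-trimethyl-1-methylidene-1,2,3,3a,4,7,8,8a-octahydroazulene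
Conditions: Zn, CH2Br2, TiCl4, THF/CH2Cl2, 0 °C → rt
Reagents that add atoms: dibromomethane, BrCBr
Why: The non-basic Lombardo methylenation (geminal dizinc reagent activated by TiCl4) converts the ketone into the exocyclic alkene without epimerising the α-stereocentre C19, which a basic ylide could invert.

Step 23
Reactants: 33 exocyclic alkene
Product: 34 (1R,3aR,7R,8aR)-7-(tert-butyldimethylsilyloxy)-5-[2-(4-methoxybenzyloxy)ethyl]-1,4,4,6-tetramethyl-1,2,3,3a,4,7,8,8a-octahydroazulen-1-ol
Conditions: Mn(dpm)3 (10 mol %; dpm = dipivaloylmethanate), PhSiH3, O2 (1 atm), i-PrOH/CH2Cl2, 0 °C → rt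
Reagents that add atoms: dioxygen, O=O
Why: Mukaiyama hydration proceeds by hydrogen-atom transfer to the 1,1-disubstituted alkene (the hindered tetrasubstituted alkene, which a peracid would attack first, is inert here) and the tertiary C23 radical should capture oxygen on the convex face of the cis-fused bicycle, syn to H19, giving the 1R alcohol with the methyl group on the concave side.

Step 24
Reactants: 34 tertiary alcohol
Product: 35 (1R,3aR,7R,8aR)-7-(tert-butyldimethylsilyloxy)-5-(2-hydroxyethyl)-1,4,4,6-tetramethyl-1,2,3,3a,4,7,8,8a-octahydroazulen-1-ol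
Conditions: DDQ, CH2Cl2/pH 7 buffer, 0 °C
Reagents that add atoms: none
Why: Oxidative cleavage of the 4-methoxybenzyl ether with DDQ frees the primary alcohol and leaves the silyl ether and the alkene.

Step 25
Reactants: 35 diol
Product: 36 (1R,3aR,7R,8aR)-7-(tert-butyldimethylsilyloxy)-5-(2-iodoethyl)-1,4,4,6-tetramethyl-1,2,3,3a,4,7,8,8a-octahydroazulen-1-ol
Conditions: I2, PPh3, imidazole, CH2Cl2, 0 °C
Reagents that add atoms: iodine, II
Why: Appel-type iodination is selective for the primary alcohol over the hindered tertiary one.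

Step 26
Reactants: 37 geranyl bromide; 38 (4-bromobut-1-yn-1-yl)trimethylsilane
Product: 40 trimethyl[(6E)-7,11-dimethyldodeca-6,10-dien-1-yn-1-yl]silane, via Grignard reagent 39 (not isolated)
Conditions: 38, Mg, THF, rt; then 37, Li2CuCl4 (3 mol %), THF, −20 → 0 °C
Reagents that add atoms: none
Why: Copper-catalysed coupling of the homopropargyl Grignard reagent with the primary allylic bromide should occur at the α-carbon (SN2) with retention of the E geometry.

Step 27
Reactants: 40 silylated dienyne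
Product: 41 (6E)-7,11-dimethyldodeca-6,10-dien-1-yne
Conditions: K2CO3 (cat.), MeOH, rt
Reagents that add atoms: none
Why: Carbonate-catalysed methanolysis of the alkynylsilane liberates the terminal alkyne.

Step 28
Reactants: 41 terminal alkyne
Product: 43 trimethyl[(7E)-8,12-dimethyltrideca-7,11-dien-2-yn-1-yl]silane, via lithium acetylide 42 (not isolated)
Conditions: n-BuLi, THF, −78 °C; Me3SiCH2I, THF, −78 °C → reflux
Reagents that add atoms: (iodomethyl)trimethylsilane, C[Si](C)(C)CI
Why: Alkylation of the lithium acetylide with the α-silyl iodide gives the propargylsilane that will terminate the cationic cascade.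

Step 29
Reactants: 43 propargylsilane
Product: 44 trimethyl(6-{(2R,3R)-3-[2-((2R)-3,3-dimethyloxiran-2-yl)ethyl]-3-methyloxiran-2-yl}hex-2-yn-1-yl)silane
Conditions: D-fructose-derived Shi ketone (60 mol %), KHSO5 (as 2KHSO5·KHSO4·K2SO4), K2CO3, Bu4NHSO4, MeCN/CH2(OMe)2/aq. Na2B4O7 buffer, 0 °C
Reagents that add atoms: potassium peroxymonosulfate, [K+].[O-]S(=O)(=O)OO
Why: Shi asymmetric epoxidation (chiral dioxirane generated in situ) should epoxidise both trisubstituted alkenes with the same facial sense to give the all-R bis-epoxide under catalyst control, the alkyne being inert.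

Step 30
Reactants: 44 bis-epoxide
Product: 46 (3R,5aR,9aR)-6-ethenylidene-2,2,5a-trimethyldecahydro-1-benzoxepin-3-ol, via trimethylsilyl ether 45 (not isolated)
Conditions: Me3SiOTf (1.2 equiv), 2,6-di-tert-butyl-4-methylpyridine, CH2Cl2, −78 °C; then K2CO3, MeOH, rt
Reagents that add atoms: none
Why: Silyl triflate activation of the terminal epoxide triggers a tandem oxa-/carbacyclisation (epoxide-initiated cation–olefin cascade) in which the inner epoxide oxygen opens the activated epoxide at C36 in the 7-endo sense and the propargylsilane attacks the resulting epoxonium ion at C8 anti to oxygen through a chair, so C5 and C34 keep their epoxide configuration, C8 is inverted, the ring fusion is trans and loss of silicon leaves the allene.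

Step 31
Reactants: 46 allene alcohol
Product: 47 triethyl{[(3R,5aR,9aR)-6-ethenylidene-2,2,5a-trimethyldecahydro-1-benzoxepin-3-yl]oxy}silane
Conditions: Et3SiCl, imidazole, DMAP, DMF, rt
Reagents that add atoms: chlorotriethylsilane, CC[Si](CC)(CC)Cl
Why: Silylation protects the hindered C5 alcohol with a group that can later be removed in the presence of the tert-butyldimethylsilyl ether.

Step 32
Reactants: 47 silylated allene
Product: 48 (3R,5aS,9aR)-2,2,5a-trimethyl-3-(triethylsilyloxy)octahydro-1-benzoxepin-6(2H)-one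
Conditions: O3, CH2Cl2, −78 °C; then Me2S, −78 °C → rt
Reagents that add atoms: ozone, [O-][O+]=O
Why: Ozonolysis cleaves both cumulated double bonds of the allene and leaves the C10 ketone.

Step 33
Reactants: 48 bicyclic ketone
Product: 49 (3R,5aS,9aR)-2,2,5a-trimethyl-3-(triethylsilyloxy)-2,3,4,5,5a,8,9,9a-octahydro-1-benzoxepin-6-yl trifluoromethanesulfonate
Conditions: KN(SiMe3)2, PhNTf2, THF, −78 °C
Reagents that add atoms: N-phenylbis(trifluoromethanesulfonimide), O=S(=O)(N(c1ccccc1)S(=O)(=O)C(F)(F)F)C(F)(F)F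
Why: The ketone can enolise only toward C29 because C8 is quaternary, so trapping of the potassium enolate with the triflimide gives a single enol triflate.

Step 34
Reactants: 36 iodide; 49 enol triflate
Product: 52 coupled triene (C10–C11 bond formed; C5 triethylsilyl ether; C16 tert-butyldimethylsilyl ether; free C23 hydroxyl), via dilithio species 50 (not isolated), via borate complex 51 (not isolated)
Conditions: 36, t-BuLi (3.1 equiv), Et2O, −78 °C; 9-MeO-9-BBN, THF, −78 °C → rt; then 49, Pd(dppf)Cl2 (10 mol %), K3PO4 (aq), DMF, rt → 45 °C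
Reagents that add atoms: none
Why: Iodine–lithium exchange (one extra equivalent of t-BuLi turns the tertiary hydroxyl into its alkoxide), capture by the methoxyborane and B-alkyl Suzuki–Miyaura coupling of the resulting borate with the enol triflate should form the C10–C11 bond without disturbing any stereocentre.

Step 35
Reactants: 52 coupled triene
Product: 54 secondary alcohol at C29 (C10–H and C29–OH both trans to the angular C8 methyl), via organoborane 53 (not isolated)
Conditions: thexylborane (from BH3·THF and 2,3-dimethylbut-2-ene), THF, 0 °C → rt; then NaOH, H2O2, 0 °C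
Reagents that add atoms: hydrogen peroxide, OO
Why: Hydroboration–oxidation adds boron to the less substituted C29 and hydrogen to C10 in a syn fashion from the face opposite the angular C8 methyl, setting C10 as R, while thexylborane does not add to the shielded tetrasubstituted C13=C14 alkene.

Step 36
Reactants: 54 secondary alcohol
Product: 55 C29 ketone
Conditions: Dess–Martin periodinane, pyridine, CH2Cl2, 0 °C → rt
Reagents that add atoms: none
Why: Dess–Martin oxidation converts the secondary C29 alcohol into the ketone, the tertiary alcohol being inert and the equatorial C10 side chain being the thermodynamically preferred epimer.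

Step 37
Reactants: 55 C29 ketone
Product: 56 tertiary alcohol at C29 (C5 triethylsilyl ether; C16 tert-butyldimethylsilyl ether)
Conditions: MeMgBr, CeCl3, THF, −78 → 0 °C
Reagents that add atoms: methylmagnesium bromide, C[Mg]Br
Why: The organocerium reagent (Imamoto conditions suppress enolisation) should add to the C29 ketone along the equatorial trajectory because axial approach is blocked by the syn-axial C8 methyl, giving the axial hydroxyl and equatorial methyl, that is C29 (S).

Step 38
Reactants: 56 bis-silyl ether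
Product: 57 C5 alcohol (C16 tert-butyldimethylsilyl ether retained)
Conditions: PPTS, MeOH/CH2Cl2, 0 °C → rt
Reagents that add atoms: none
Why: Mild acid methanolysis removes the secondary triethylsilyl ether selectively in the presence of the tert-butyldimethylsilyl ether.

Step 39
Reactants: 57 C5 alcohol
Product: 58 C5 acetate (C16 tert-butyldimethylsilyl ether)
Conditions: Ac2O, pyridine, DMAP (cat.), CH2Cl2, 0 °C → rt
Reagents that add atoms: acetic anhydride, CC(=O)OC(C)=O
Why: Acetylation under nucleophilic catalysis esterifies the only free secondary alcohol, the two tertiary alcohols being too hindered to react under these conditions.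

Step 40
Reactants: 58 silylated acetate
Product: 59 CNP0157376.1
Conditions: HF·pyridine, pyridine, THF, 0 °C → rt
Reagents that add atoms: none
Why: Buffered fluoride cleaves the remaining silyl ether without touching the acetate or ionising the allylic alcohol, giving the target.

**Compound list**

1 | methyl 2-methylpropanoate (methyl isobutyrate) | COC(=O)C(C)C | starting material
2 | acrolein (prop-2-enal) | C=CC=O | starting material
3 | propanoyl chloride | CCC(=O)Cl | starting material
4 | lithium 1-methoxy-2,2-dimethyl-1-oxopent-4-en-3-olate (racemic) | [Li+].[O-]C(C=C)C(C)(C)C(=O)OC | intermediate (not isolated)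
5 | methyl 2,2-dimethyl-3-(propanoyloxy)pent-4-enoate (racemic) | CCC(=O)OC(C=C)C(C)(C)C(=O)OC | intermediate
6 | 6-ethenyl-3,5,5-trimethyloxane-2,4-dione (racemic at C6; C3 epimers and enol) | CC1C(=O)OC(C=C)C(C)(C)C1=O | intermediate
7 | 6-ethenyl-3,5,5-trimethyl-2-oxo-5,6-dihydro-2H-pyran-4-yl trifluoromethanesulfonate (racemic) | CC1=C(OS(=O)(=O)C(F)(F)F)C(C)(C)C(C=C)OC1=O | intermediate
8 | 4-methoxybenzyl alcohol | COc1ccc(CO)cc1 | starting material
9 | ethyl vinyl ether | CCOC=C | starting material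
10 | 4-methoxybenzyl vinyl ether | COc1ccc(COC=C)cc1 | intermediate
11 | 9-[2-(4-methoxybenzyloxy)ethyl]-9-borabicyclo[3.3.1]nonane | COc1ccc(COCCB2C3CCCC2CCC3)cc1 | intermediate (not isolated)
12 | 6-ethenyl-4-[2-(4-methoxybenzyloxy)ethyl]-3,5,5-trimethyl-5,6-dihydro-2H-pyran-2-one (racemic) | CC1=C(CCOCc2ccc(OC)cc2)C(C)(C)C(C=C)OC1=O | intermediate
13 | (2Z)-5-hydroxy-N-methoxy-3-[2-(4-methoxybenzyloxy)ethyl]-N,2,4,4-tetramethylhepta-2,6-dienamide (racemic) | CON(C)C(=O)/C(C)=C(/CCOCc1ccc(OC)cc1)C(C)(C)C(O)C=C | intermediate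
14 | (2Z)-N-methoxy-3-[2-(4-methoxybenzyloxy)ethyl]-N,2,4,4-tetramethyl-5-(triethylsilyloxy)hepta-2,6-dienamide (racemic) | CON(C)C(=O)/C(C)=C(/CCOCc1ccc(OC)cc1)C(C)(C)C(O[Si](CC)(CC)CC)C=C | intermediate
15 | penta-1,4-dien-3-ol | C=CC(O)C=C | starting material
16 | 3-(triethylsilyloxy)penta-1,4-diene | C=CC(O[Si](CC)(CC)CC)C=C | intermediate
17 | 9-[3-(triethylsilyloxy)pent-4-en-1-yl]-9-borabicyclo[3.3.1]nonane (racemic) | C=CC(O[Si](CC)(CC)CC)CCB1C2CCCC1CCC2 | intermediate (not isolated)
18 | 3-(triethylsilyloxy)pent-4-en-1-ol (racemic) | OCCC(O[Si](CC)(CC)CC)C=C | intermediate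
19 | 5-iodo-3-(triethylsilyloxy)pent-1-ene (racemic) | ICCC(O[Si](CC)(CC)CC)C=C | intermediate
20 | [3-(triethylsilyloxy)pent-4-en-1-yl]lithium (racemic) | [Li]CCC(O[Si](CC)(CC)CC)C=C | intermediate (not isolated)
21 | (7Z)-8-[2-(4-methoxybenzyloxy)ethyl]-7,9,9-trimethyl-3,10-bis(triethylsilyloxy)dodeca-1,7,11-trien-6-one (C3/C10 stereo-mixture) | C=CC(O[Si](CC)(CC)CC)CCC(=O)/C(C)=C(/CCOCc1ccc(OC)cc1)C(C)(C)C(O[Si](CC)(CC)CC)C=C | intermediate
22 | (6R,7Z)-8-[2-(4-methoxybenzyloxy)ethyl]-7,9,9-trimethyl-3,10-bis(triethylsilyloxy)dodeca-1,7,11-trien-6-ol (C3/C10 epimer mixture) | C=CC(O[Si](CC)(CC)CC)CC[C@@H](O)/C(C)=C(/CCOCc1ccc(OC)cc1)C(C)(C)C(O[Si](CC)(CC)CC)C=C | intermediate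
23 | (6R,7Z)-6-(tert-butyldimethylsilyloxy)-8-[2-(4-methoxybenzyloxy)ethyl]-7,9,9-trimethyl-3,10-bis(triethylsilyloxy)dodeca-1,7,11-triene (C3/C10 epimer mixture) | C=CC(O[Si](CC)(CC)CC)CC[C@@H](O[Si](C)(C)C(C)(C)C)/C(C)=C(/CCOCc1ccc(OC)cc1)C(C)(C)C(O[Si](CC)(CC)CC)C=C | intermediate
24 | (6R,7Z)-6-(tert-butyldimethylsilyloxy)-8-[2-(4-methoxybenzyloxy)ethyl]-7,9,9-trimethyldodeca-1,7,11-triene-3,10-diol (C3/C10 epimer mixture) | C=CC(O)CC[C@@H](O[Si](C)(C)C(C)(C)C)/C(C)=C(/CCOCc1ccc(OC)cc1)C(C)(C)C(O)C=C | intermediate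
25 | (6Z,8R)-8-(tert-butyldimethylsilyloxy)-6-[2-(4-methoxybenzyloxy)ethyl]-5,5,7-trimethylcyclodeca-2,6-diene-1,4-diol (C1/C4 epimers; C2=C3 geometry undefined) | OC1C=CC(O)C(C)(C)/C(CCOCc2ccc(OC)cc2)=C(C)\[C@H](O[Si](C)(C)C(C)(C)C)CC1 | intermediate
26 | (6Z,8R)-8-(tert-butyldimethylsilyloxy)-6-[2-(4-methoxybenzyloxy)ethyl]-5,5,7-trimethylcyclodec-6-ene-1,4-diol (C1/C4 epimers) | OC1CCC(O)C(C)(C)/C(CCOCc2ccc(OC)cc2)=C(C)\[C@H](O[Si](C)(C)C(C)(C)C)CC1 | intermediate
27 | (6Z,8R)-8-(tert-butyldimethylsilyloxy)-6-[2-(4-methoxybenzyloxy)ethyl]-5,5,7-trimethylcyclodec-6-ene-1,4-dione | O=C1CCC(=O)C(C)(C)/C(CCOCc2ccc(OC)cc2)=C(C)\[C@H](O[Si](C)(C)C(C)(C)C)CC1 | intermediate (key-step precursor)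
28 | (7R)-7-(tert-butyldimethylsilyloxy)-3a-hydroxy-5-[2-(4-methoxybenzyloxy)ethyl]-4,4,6-trimethyl-3,3a,4,7,8,8a-hexahydroazulen-1(2H)-one (ring-fusion centres undefined) | O=C1CCC2(O)C1C[C@@H](O[Si](C)(C)C(C)(C)C)C(C)=C(CCOCc1ccc(OC)cc1)C2(C)C | intermediate (not isolated)
29 | (7R)-7-(tert-butyldimethylsilyloxy)-5-[2-(4-methoxybenzyloxy)ethyl]-4,4,6-trimethyl-2,3,7,8-tetrahydroazulen-1(4H)-one | O=C1CCC2=C1C[C@@H](O[Si](C)(C)C(C)(C)C)C(C)=C(CCOCc1ccc(OC)cc1)C2(C)C | intermediate (key-step product)
30 | (1R,7R)-7-(tert-butyldimethylsilyloxy)-5-[2-(4-methoxybenzyloxy)ethyl]-4,4,6-trimethyl-1,2,3,4,7,8-hexahydroazulen-1-ol | O[C@@H]1CCC2=C1C[C@@H](O[Si](C)(C)C(C)(C)C)C(C)=C(CCOCc1ccc(OC)cc1)C2(C)C | intermediate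
31 | (1R,3aR,7R,8aR)-7-(tert-butyldimethylsilyloxy)-5-[2-(4-methoxybenzyloxy)ethyl]-4,4,6-trimethyl-1,2,3,3a,4,7,8,8a-octahydroazulen-1-ol | COc1ccc(COCCC2=C(C)[C@H](O[Si](C)(C)C(C)(C)C)C[C@@H]3[C@@H](CC[C@H]3O)C2(C)C)cc1 | intermediate
32 | (3aR,7R,8aR)-7-(tert-butyldimethylsilyloxy)-5-[2-(4-methoxybenzyloxy)ethyl]-4,4,6-trimethyl-3,3a,4,7,8,8a-hexahydroazulen-1(2H)-one | COc1ccc(COCCC2=C(C)[C@H](O[Si](C)(C)C(C)(C)C)C[C@@H]3[C@@H](CCC3=O)C2(C)C)cc1 | intermediate
33 | (3aR,7R,8aR)-7-(tert-butyldimethylsilyloxy)-5-[2-(4-methoxybenzyloxy)ethyl]-4,4,6-trimethyl-1-methylidene-1,2,3,3a,4,7,8,8a-octahydroazulene | COc1ccc(COCCC2=C(C)[C@H](O[Si](C)(C)C(C)(C)C)C[C@@H]3[C@@H](CCC3=C)C2(C)C)cc1 | intermediate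
34 | (1R,3aR,7R,8aR)-7-(tert-butyldimethylsilyloxy)-5-[2-(4-methoxybenzyloxy)ethyl]-1,4,4,6-tetramethyl-1,2,3,3a,4,7,8,8a-octahydroazulen-1-ol | COc1ccc(COCCC2=C(C)[C@H](O[Si](C)(C)C(C)(C)C)C[C@@H]3[C@@H](CC[C@@]3(C)O)C2(C)C)cc1 | intermediate
35 | (1R,3aR,7R,8aR)-7-(tert-butyldimethylsilyloxy)-5-(2-hydroxyethyl)-1,4,4,6-tetramethyl-1,2,3,3a,4,7,8,8a-octahydroazulen-1-ol | OCCC1=C(C)[C@H](O[Si](C)(C)C(C)(C)C)C[C@@H]2[C@@H](CC[C@@]2(C)O)C1(C)C | intermediate
36 | (1R,3aR,7R,8aR)-7-(tert-butyldimethylsilyloxy)-5-(2-iodoethyl)-1,4,4,6-tetramethyl-1,2,3,3a,4,7,8,8a-octahydroazulen-1-ol | ICCC1=C(C)[C@H](O[Si](C)(C)C(C)(C)C)C[C@@H]2[C@@H](CC[C@@]2(C)O)C1(C)C | intermediate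
37 | geranyl bromide ((2E)-1-bromo-3,7-dimethylocta-2,6-diene) | CC(C)=CCC/C(C)=C/CBr | starting material
38 | (4-bromobut-1-yn-1-yl)trimethylsilane | C[Si](C)(C)C#CCCBr | starting material
39 | [4-(trimethylsilyl)but-3-yn-1-yl]magnesium bromide | C[Si](C)(C)C#CCC[Mg]Br | intermediate (not isolated)
40 | trimethyl[(6E)-7,11-dimethyldodeca-6,10-dien-1-yn-1-yl]silane | CC(C)=CCC/C(C)=C/CCCC#C[Si](C)(C)C | intermediate
41 | (6E)-7,11-dimethyldodeca-6,10-dien-1-yne | CC(C)=CCC/C(C)=C/CCCC#C | intermediate
42 | [(6E)-7,11-dimethyldodeca-6,10-dien-1-yn-1-yl]lithium | CC(C)=CCC/C(C)=C/CCCC#C[Li] | intermediate (not isolated)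
43 | trimethyl[(7E)-8,12-dimethyltrideca-7,11-dien-2-yn-1-yl]silane | CC(C)=CCC/C(C)=C/CCCC#CC[Si](C)(C)C | intermediate
44 | trimethyl(6-{(2R,3R)-3-[2-((2R)-3,3-dimethyloxiran-2-yl)ethyl]-3-methyloxiran-2-yl}hex-2-yn-1-yl)silane | CC1(C)O[C@@H]1CC[C@@]1(C)O[C@@H]1CCCC#CC[Si](C)(C)C | intermediate
45 | {[(3R,5aR,9aR)-6-ethenylidene-2,2,5a-trimethyldecahydro-1-benzoxepin-3-yl]oxy}trimethylsilane | C[Si](C)(C)O[C@@H]1CC[C@]2(C)C(=C=C)CCC[C@H]2OC1(C)C | intermediate (not isolated)
46 | (3R,5aR,9aR)-6-ethenylidene-2,2,5a-trimethyldecahydro-1-benzoxepin-3-ol (trans-fused) | O[C@@H]1CC[C@]2(C)C(=C=C)CCC[C@H]2OC1(C)C | intermediate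
47 | triethyl{[(3R,5aR,9aR)-6-ethenylidene-2,2,5a-trimethyldecahydro-1-benzoxepin-3-yl]oxy}silane | CC[Si](CC)(CC)O[C@@H]1CC[C@]2(C)C(=C=C)CCC[C@H]2OC1(C)C | intermediate
48 | (3R,5aS,9aR)-2,2,5a-trimethyl-3-(triethylsilyloxy)octahydro-1-benzoxepin-6(2H)-one | CC[Si](CC)(CC)O[C@@H]1CC[C@]2(C)C(=O)CCC[C@H]2OC1(C)C | intermediate
49 | (3R,5aS,9aR)-2,2,5a-trimethyl-3-(triethylsilyloxy)-2,3,4,5,5a,8,9,9a-octahydro-1-benzoxepin-6-yl trifluoromethanesulfonate | CC[Si](CC)(CC)O[C@@H]1CC[C@]2(C)C(OS(=O)(=O)C(F)(F)F)=CCC[C@H]2OC1(C)C | intermediate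
50 | dilithio derivative of 36 (C11–Li and C23–OLi) | [Li]CCC1=C(C)[C@H](O[Si](C)(C)C(C)(C)C)C[C@@H]2[C@@H](CC[C@@]2(C)O[Li])C1(C)C | intermediate (not isolated)
51 | dilithium B-alkyl-B-methoxy-9-borabicyclo[3.3.1]nonane borate of 50 | [Li+].[Li+].CO[B-]1(CCC2=C(C)[C@H](O[Si](C)(C)C(C)(C)C)C[C@@H]3[C@@H](CC[C@@]3(C)[O-])C2(C)C)C2CCCC1CCC2 | intermediate (not isolated)
52 | (1R,3aR,7R,8aR)-7-(tert-butyldimethylsilyloxy)-1,4,4,6-tetramethyl-5-{2-[(3R,5aR,9aR)-2,2,5a-trimethyl-3-(triethylsilyloxy)-2,3,4,5,5a,8,9,9a-octahydro-1-benzoxepin-6-yl]ethyl}-1,2,3,3a,4,7,8,8a-octahydroazulen-1-ol | CC[Si](CC)(CC)O[C@@H]1CC[C@]2(C)C(CCC3=C(C)[C@H](O[Si](C)(C)C(C)(C)C)C[C@@H]4[C@@H](CC[C@@]4(C)O)C3(C)C)=CCC[C@H]2OC1(C)C | intermediate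
53 | thexyl(alkyl)borane adduct of 52 (boron on C29, hydrogen on C10, both trans to the C8 methyl) | CC[Si](CC)(CC)O[C@@H]1CC[C@]2(C)[C@@H](CCC3=C(C)[C@H](O[Si](C)(C)C(C)(C)C)C[C@@H]4[C@@H](CC[C@@]4(C)O)C3(C)C)[C@H](BC(C)(C)C(C)C)CC[C@H]2OC1(C)C | intermediate (not isolated)
54 | (3R,5aR,6R,7R,9aR)-6-{2-[(1R,3aR,7R,8aR)-7-(tert-butyldimethylsilyloxy)-1-hydroxy-1,4,4,6-tetramethyl-1,2,3,3a,4,7,8,8a-octahydroazulen-5-yl]ethyl}-2,2,5a-trimethyl-3-(triethylsilyloxy)decahydro-1-benzoxepin-7-ol | CC[Si](CC)(CC)O[C@@H]1CC[C@]2(C)[C@@H](CCC3=C(C)[C@H](O[Si](C)(C)C(C)(C)C)C[C@@H]4[C@@H](CC[C@@]4(C)O)C3(C)C)[C@H](O)CC[C@H]2OC1(C)C | intermediate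
55 | (3R,5aR,6R,9aR)-6-{2-[(1R,3aR,7R,8aR)-7-(tert-butyldimethylsilyloxy)-1-hydroxy-1,4,4,6-tetramethyl-1,2,3,3a,4,7,8,8a-octahydroazulen-5-yl]ethyl}-2,2,5a-trimethyl-3-(triethylsilyloxy)octahydro-1-benzoxepin-7(2H)-one | CC[Si](CC)(CC)O[C@@H]1CC[C@]2(C)[C@@H](CCC3=C(C)[C@H](O[Si](C)(C)C(C)(C)C)C[C@@H]4[C@@H](CC[C@@]4(C)O)C3(C)C)C(=O)CC[C@H]2OC1(C)C | intermediate
56 | (3R,5aR,6R,7S,9aR)-6-{2-[(1R,3aR,7R,8aR)-7-(tert-butyldimethylsilyloxy)-1-hydroxy-1,4,4,6-tetramethyl-1,2,3,3a,4,7,8,8a-octahydroazulen-5-yl]ethyl}-2,2,5a,7-tetramethyl-3-(triethylsilyloxy)decahydro-1-benzoxepin-7-ol | CC[Si](CC)(CC)O[C@@H]1CC[C@]2(C)[C@@H](CCC3=C(C)[C@H](O[Si](C)(C)C(C)(C)C)C[C@@H]4[C@@H](CC[C@@]4(C)O)C3(C)C)[C@@](C)(O)CC[C@H]2OC1(C)C | intermediate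
57 | (3R,5aR,6R,7S,9aR)-6-{2-[(1R,3aR,7R,8aR)-7-(tert-butyldimethylsilyloxy)-1-hydroxy-1,4,4,6-tetramethyl-1,2,3,3a,4,7,8,8a-octahydroazulen-5-yl]ethyl}-2,2,5a,7-tetramethyldecahydro-1-benzoxepine-3,7-diol | O[C@@H]1CC[C@]2(C)[C@@H](CCC3=C(C)[C@H](O[Si](C)(C)C(C)(C)C)C[C@@H]4[C@@H](CC[C@@]4(C)O)C3(C)C)[C@@](C)(O)CC[C@H]2OC1(C)C | intermediate
58 | (3R,5aR,6R,7S,9aR)-6-{2-[(1R,3aR,7R,8aR)-7-(tert-butyldimethylsilyloxy)-1-hydroxy-1,4,4,6-tetramethyl-1,2,3,3a,4,7,8,8a-octahydroazulen-5-yl]ethyl}-7-hydroxy-2,2,5a,7-tetramethyldecahydro-1-benzoxepin-3-yl acetate | CC(=O)O[C@@H]1CC[C@]2(C)[C@@H](CCC3=C(C)[C@H](O[Si](C)(C)C(C)(C)C)C[C@@H]4[C@@H](CC[C@@]4(C)O)C3(C)C)[C@@](C)(O)CC[C@H]2OC1(C)C | intermediate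
59 | CNP0157376.1: (3R,5aR,6R,7S,9aR)-6-{2-[(1R,3aR,7R,8aR)-1,7-dihydroxy-1,4,4,6-tetramethyl-1,2,3,3a,4,7,8,8a-octahydroazulen-5-yl]ethyl}-7-hydroxy-2,2,5a,7-tetramethyldecahydro-1-benzoxepin-3-yl acetate | CC(=O)O[C@@H]1CC[C@]2(C)[C@@H](CCC3=C(C)[C@H](O)C[C@@H]4[C@@H](CC[C@@]4(C)O)C3(C)C)[C@@](C)(O)CC[C@H]2OC1(C)C | target

**Totals.** Total step count: 40. Longest linear sequence: 28 steps (steps 1–3, 5–7, 11–25 and 34–40).

**Steps most likely to fail**

Step 15 (ring-closing metathesis). The medium-ring closure may stall or give oligomers because of transannular strain and because the C20 vinyl group is neopentylic. The fallback replaces the ten-membered closure by a seven-membered one through a temporary silicon tether. Setting out from diol 24, dichlorodiphenylsilane and imidazole in DMF under high dilution should bridge the C20 and C23 oxygens to give the diphenylsilylene-bridged triene F1. Second-generation Grubbs catalyst should then close the 1,3-dioxa-2-silacycloheptene, giving the bicyclic siloxane F2, in which C21=C22 is necessarily Z and the carbocycle is complete. K2CO3 in methanol removes the silylene and the route is rejoined at 25.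

Step 18 (key step). The reversible aldol addition may proceed while the elimination of the hindered tertiary hydroxyl stalls, or long exposure to base may erode the silyl ether. The fallback runs addition and dehydration as separate operations. Setting out from 27, brief treatment with KOt-Bu at 0 °C is stopped at ketol 28, which is isolated and dehydrated under non-basic conditions with Martin sulfurane (Ph2S[OC(CF3)2Ph]2, CH2Cl2, rt). Any β,γ-unsaturated isomer is moved into conjugation with catalytic DBU, and the route is rejoined at 29. This fallback makes no new compound F0.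

Step 23 (Mukaiyama hydration). Oxygen capture by the C23 radical may show poor facial selectivity, or reduction to the alkane may compete. The fallback builds the carbinol by two-electron chemistry. Setting out from 33, OsO4 (cat.) with N-methylmorpholine N-oxide should dihydroxylate the unhindered exocyclic alkene from the convex face and give the diol F3. Selective sulfonylation of the primary hydroxyl (TsCl, pyridine) should give the tosylate F4, and LiEt3BH should reduce the C–O bond (through the spiro-epoxide) to the methyl group, rejoining the route at 34.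

**Further compounds**

F1 | step 15 | diphenylsilylene-bridged triene (C20 and C23 oxygens of 24 joined by SiPh2) | C=CC1CC[C@@H](O[Si](C)(C)C(C)(C)C)/C(C)=C(/CCOCc2ccc(OC)cc2)C(C)(C)C(C=C)O[Si](c2ccccc2)(c2ccccc2)O1
F2 | step 15 | bicyclic siloxane (C21=C22 Z within a 2,2-diphenyl-1,3-dioxa-2-silacyclohept-5-ene bridging C20 and C23 of the cyclodecene) | O1[Si](c2ccccc2)(c2ccccc2)OC2C=CC1CC[C@@H](O[Si](C)(C)C(C)(C)C)/C(C)=C(/CCOCc1ccc(OC)cc1)C2(C)C
F0 | step 18 | none | none
F3 | step 23 | (1R,3aR,7R,8aR)-7-(tert-butyldimethylsilyloxy)-1-(hydroxymethyl)-5-[2-(4-methoxybenzyloxy)ethyl]-4,4,6-trimethyl-1,2,3,3a,4,7,8,8a-octahydroazulen-1-ol | COc1ccc(COCCC2=C(C)[C@H](O[Si](C)(C)C(C)(C)C)C[C@@H]3[C@@H](CC[C@@]3(CO)O)C2(C)C)cc1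
F4 | step 23 | [(1R,3aR,7R,8aR)-7-(tert-butyldimethylsilyloxy)-1-hydroxy-5-[2-(4-methoxybenzyloxy)ethyl]-4,4,6-trimethyl-1,2,3,3a,4,7,8,8a-octahydroazulen-1-yl]methyl 4-methylbenzenesulfonate | COc1ccc(COCCC2=C(C)[C@H](O[Si](C)(C)C(C)(C)C)C[C@@H]3[C@@H](CC[C@@]3(COS(=O)(=O)c4ccc(C)cc4)O)C2(C)C)cc1
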